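Readings and results are calculated for substances that don't exist; scatter was added.

I began at the late end of the elm and birch runs, where the curves lie nearly flat and a reading shows how making and loss shared out the charge.

| flask | starting material | reagent | remark | time |
|---|---|---|---|---|
| oak | 0.25 M | 0.083 M | run made earlier |  |
| elm | 0.25 M | 0.40 M | run made earlier |  |
| birch | 0.18 M | 0.25 M | run made earlier |  |
| autumn | 0.080 M | 0.150 M |  | 6.0 min |
| midnight | 0.25 M | 0.250 M |  | 6.0 min |
| summer | 0.40 M | 0.0600 M |  | 6.0 min |
| winter | 0.80 M | 0.0600 M |  | 6.0 min |
| spring | 0.25 M | 0.120 M |  | 6.0 min |

- oak (time / min: target / %): 0.250: 0.7; 0.833: 0.3; 1.33: 0.9; 2.50: 4.2; 3.00: 10.5; 4.00: 23.0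
- elm (time / min: target / %): 0.667: 24.6; 1.33: 91.7; 2.00: 94.5; 3.00: 94.1; 4.00: 93.7
- birch (time / min: target / %): 0.417: 1.4; 1.00: 2.0; 2.00: 70.7; 3.00: 88.0; 4.00: 90.1

(readings scatter by 0.5 percentage points)



- the flasks by amount of target, in percent of the starting material charged, highest first, at 6.0 min (autumn / midnight / summer / winter / spring)
- the amount of target, in percent of the starting material charged of the flask you put first, at 6.0 min
- the amount of target, in percent of the starting material charged of the flask you put last, at 6.0 min

The elm run held more reagent than starting material, yet its target stood at 94.1% at 3.00 min, so a share of the starting material had gone elsewhere. The birch run, also richer in reagent than in starting material, stood at 90.1% at 4.00 min.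

The curves rise slowly and then fast, so I took it that making feeds on something it makes. I guessed that a loss step joins one starting material to one target, and that whatever making feeds on grows in step with target. That factor then cancels, and loss steps per making step equal a fixed concentration divided by the reagent present. I worked with the fraction of reagent left, not the target made. Summed over the run, the loss steps come to that concentration times ln(reagent charged / reagent left). Each loss step costs target two units of the charge, and reagent used is the mean of the charge and the final target.

I reckoned that concentration in two independent ways. Elm gave 0.00791 M and birch gave 0.00773 M. These flasks have different charges, so I trusted the agreement. Their mean is the loss constant, the reagent concentration at which a loss step keeps pace with a making step, a selectivity factor in concentration units: 0.00782 M.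

Birch, with midnight's reagent charge, was nearly flat by 4.00 min, so I treated midnight as finished at 6.0 min. Midnight's two charges are equal, so its reagent left equals its loss steps. The fraction left is therefore the loss constant over the charge, 0.0313, times ln(1 / fraction left). Repeated substitution gave 7.99%, and target is one minus twice that fraction, 84.0%. Copying elm's flat reading to midnight parts from this by 10 percentage points, and the copy is what cheats, since elm kept more of its reagent, 39.3%, than midnight's 7.99%.

The forecast gave the order midnight > autumn > spring > summer > winter, with midnight at 88% (80% to 94%), “finishes by about 3 min, near 88%”, and winter at 5% (2.5% to 7.5%); its midnight figure stood above mine.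

The simulation gave the order midnight > autumn > spring > summer > winter, with midnight at 83.8% and winter at 0.141%.

    starting material + reagent → target + released group (k = 1.57 × 10⁻⁵ M⁻¹ s⁻¹)
    starting material + reagent + released group → target + 2 released group (k = 2.42 M⁻² s⁻¹)
    starting material + target → side product (k = 0.0205 M⁻¹ s⁻¹)

At 6.00 min, midnight held 0.170% of its starting material and 8.17% of its own reagent charge, against my reckoned 7.99%. One minus twice that simulated fraction gives 83.7% target.

Cutting midnight's reagent to 0.15 M makes reagent the limiting reagent, with 0.0921% of its charge left at 6.00 min. Reagent used minus the loss steps from the loss constant gives 38.1% target. The computed flask holds 40.6%.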